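I decided to count the rounds of the catalyst instead of following the solid. In this flask the solid substrate dissolves into starting material. Free catalyst takes that up and passes through catalyst intermediate A to catalyst intermediate B, which either releases product and free catalyst or meets the capture agent and becomes trapped intermediate.

    starting material + free catalyst → catalyst intermediate A (k1 = 120 /M/s)
    catalyst intermediate A → catalyst intermediate B (k2 = 230 /s)
    catalyst intermediate B → free catalyst + product (k3 = 98 /s)
    solid substrate ⇌ starting material, rate k4*(cs4 - [starting material]) while solid is left; crystals form when [starting material] > cs4 (cs4 = 0.16 M, k4 = 0.69 /s)
    capture agent + catalyst intermediate B → trapped intermediate (k5 = 11 /M/s)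

solid substrate 1.5 M; capture agent 0.0750 M; free catalyst 4.6 mM; time 40 s

- amber: doubling the solubility in step 4, all else as stated
- teal: doubling the amount of free catalyst, all else as stated
- violet: doubling the dissolution coefficient of step 4, all else as stated

1. amount of product at 40 s, in percent of the solid substrate charged
2. the change that raises the amount of product at 40 s, in percent of the solid substrate charged most ("none" if none brings more than 2 percentage points) (amber / teal / violet / none)
3. amount of product at 40 s, in percent of the solid substrate charged, after amber

At each pass, catalyst intermediate B faces two rates. Release runs at 98 /s. I treated capture as pseudo-first-order, because the capture agent stands 16.3 times above the catalyst, so its rate is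

capture rate = 0.825 /s

N = release rate / capture rate = 119

N, the turnover number, is the product released on average per catalyst before capture. Multiplied by the catalyst charge, it gives an estimate of the product to expect:

expected product = 0.546 M, or 36.4 % of the solid substrate charged

Dissolving into a solution kept empty, with the solid never running out, could deliver 294 % by 40 s, more than this estimate. I therefore committed to the estimate as y, though my reckoning did not say how soon it is reached. Neither amber nor violet enters N, while teal doubles the estimate to 72.8 %, so I chose teal.

The forecast gave 36.8 %, teal, and 37.5 % after amber, a little above my estimate. Its ground was: “higher solubility or faster dissolution only reaches the same cap sooner”.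

The simulation gave 37.0 %, teal and 37.6 % after amber. Teal gained 38 percentage points, amber 0.59 points and violet 0.17 points.

In this flask, with 98.4 % of the catalyst trapped at 40.0 s, the readings give 123 product per trapped catalyst, against N of 119. The neighbouring flask holds 0.019 M of capture agent, so there N is 469 and the estimate is 144 % of the charge, above the charge itself. That flask read 88.4 % at 40.0 s, with 11 % of the solid substrate still there, solid or dissolved, and 57.1 % of the catalyst trapped, which is 505 product per trapped catalyst.

(Its constants are made up; no experiment stands behind them.)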